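**Retrosynthetic overview**

1. Cembrane numbering is used throughout: C1 lactone-ring CH, C2–C3 ring CH2–CH2, C4 quaternary C–O (bears the C18 methyl), C5 ketone, C8 C(OH)CH3, C9 and C12 THF carbons, C13 CHOH, C15=C17 exocyclic alkene, C16 lactone C=O. The last disconnection is C15=C17, made by decarboxylative methylenation, so C15 is carried as a malonate carbon.
2. Key disconnection: bonds C2–C3 and O–C4 together, by a photoredox radical–polar crossover cascade on a linear precursor. A C2 radical closes the 14-membered carbocycle on C3, and the C4 cation that follows is captured by a C16 ester oxygen to close the oxepan-2-one.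
3. Enabling feature: C4 is both the tertiary O-carbon of the oxepanone and the α-carbon of the C5 ketone, and it carries C3 and a methyl, so C3/C4/C18/C5 are a disguised isopropenyl ketone CH2=C(CH3)–C(=O), used as its silyl dienol ether. C2 lies four carbons from O13, so O13–C13–C14–C1–C2 plus one formyl carbon form a six-membered lactol that stores the C2 radical.
4. Linear precursor: the cis-2,5-disubstituted THF with C8, C9, C12, C13 comes from Shi bis-epoxidation of an (E,E)-dienoate (two Johnson–Claisen rearrangements from methacrolein) and an epoxy-acid cascade. C1 comes from an organocatalytic malonate addition to an enal.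
5. Ring order: THF with a temporary γ-lactone, then the temporary δ-lactol, then the 14-membered carbocycle and the ε-lactone together in the key step.

Key step: step 12

Remark: the γ-hydroxy ketones from step 7 onward are drawn open-chain although they can close reversibly to five-membered hemiketals; this is assumed not to change their reactivity in steps 8 to 11.

**Route**

Step 1
Reactants: 1 methacrolein; 2 allylmagnesium bromide
Product: 3 rac-2-methylhexa-1,5-dien-3-ol
Conditions: CH2=CHCH2MgBr (1.1 equiv), Et2O, −78 → 0 °C; aq. NH4Cl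
Reagents that add atoms: allylmagnesium bromide (2), C=CC[Mg]Br
Why: Grignard 1,2-addition to the enal carbonyl should give the racemic isopropenyl carbinol, whose stereocentre is erased in step 2.

Step 2
Reactants: 3 rac-2-methylhexa-1,5-dien-3-ol; 4 triethyl orthoacetate
Product: 5 ethyl (4E)-4-methylocta-4,7-dienoate
Conditions: CH3C(OEt)3 (5 equiv), EtCO2H (5 mol %), 140 °C, ethanol distilled off
Reagents that add atoms: triethyl orthoacetate (4), CCOC(C)(OCC)OCC
Why: Johnson–Claisen rearrangement through a chair transition state with the allyl substituent equatorial should give the (E)-trisubstituted alkene and add two carbons.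

Step 3
Reactants: 5 ethyl (4E)-4-methylocta-4,7-dienoate; 6 isopropenylmagnesium bromide
Product: 8 rac-(6E)-2,6-dimethyldeca-1,6,9-trien-3-ol, via (4E)-4-methylocta-4,7-dienal 7 (not isolated)
Conditions: i-Bu2AlH (1.05 equiv), CH2Cl2, −78 °C; then CH2=C(CH3)MgBr (1.5 equiv), THF, −78 → 0 °C
Reagents that add atoms: isopropenylmagnesium bromide (6), CC(=C)[Mg]Br
Why: Low-temperature ester reduction stops at the aluminium hemiacetal, which releases the aldehyde on warming for Grignard 1,2-addition in the same flask, giving the racemic carbinol for the second Claisen step.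

Step 4
Reactants: 8 rac-(6E)-2,6-dimethyldeca-1,6,9-trien-3-ol; 4 triethyl orthoacetate
Product: 9 ethyl (4E,8E)-4,8-dimethyldodeca-4,8,11-trienoate
Conditions: CH3C(OEt)3 (5 equiv), EtCO2H (5 mol %), 140 °C, ethanol distilled off
Reagents that add atoms: triethyl orthoacetate (4), CCOC(C)(OCC)OCC
Why: A second Johnson–Claisen rearrangement should set the second (E)-trisubstituted alkene by the same chair model and complete the C5–C14 chain with its two methyl branches.

Step 5
Reactants: 9 ethyl (4E,8E)-4,8-dimethyldodeca-4,8,11-trienoate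
Product: 10 ethyl (4S,5S,8S,9S)-4,5:8,9-diepoxy-4,8-dimethyldodec-11-enoate
Conditions: L-fructose-derived Shi ketone (0.6 equiv), Oxone (2KHSO5·KHSO4·K2SO4), K2CO3, Bu4NHSO4, MeCN/CH2(OMe)2, aq. Na2B4O7 buffer (pH 10.5), 0 °C
Reagents that add atoms: potassium peroxymonosulfate (Oxone), [K+].[O-]S(=O)(=O)OO
Why: In the Shi epoxidation the chiral dioxirane should epoxidise both trisubstituted (E)-alkenes through the spiro transition state with the same facial sense (catalyst control; the D-fructose-derived ketone gives the (R,R)-epoxides from such alkenes, so its enantiomer gives the (S,S)-epoxides needed), while the monosubstituted alkene reacts too slowly to compete.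

Step 6
Reactants: 10 ethyl (4S,5S,8S,9S)-4,5:8,9-diepoxy-4,8-dimethyldodec-11-enoate
Product: 12 (5R)-5-[(2S,5R)-5-[(1S)-1-hydroxybut-3-en-1-yl]-5-methyloxolan-2-yl]-5-methyloxolan-2-one, via bis-epoxy acid 11 (not isolated)
Conditions: LiOH, THF/H2O, 0 → 23 °C; 1 M HCl to pH 3; then camphorsulfonic acid (10 mol %), CH2Cl2, 0 → 23 °C
Reagents that add atoms: lithium hydroxide, [Li+].[OH-]
Why: After saponification, an acid-triggered epoxide-opening cascade should run in one direction, the carboxyl opening the near epoxide 5-exo at its tertiary carbon with inversion and the freed secondary hydroxyl opening the far epoxide 5-exo at its tertiary carbon with inversion, which fixes C8 (R), C9 (S), C12 (R), C13 (S) and the cis-THF.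

Step 7
Reactants: 12 the lactone of step 6; 6 isopropenylmagnesium bromide
Product: 13 (6R)-6-hydroxy-6-[(2S,5R)-5-[(1S)-1-hydroxybut-3-en-1-yl]-5-methyloxolan-2-yl]-2-methylhept-1-en-3-one
Conditions: CH2=C(CH3)MgBr (2.5 equiv), THF, −78 → −40 °C; aq. NH4Cl at −78 °C
Reagents that add atoms: isopropenylmagnesium bromide (6), CC(=C)[Mg]Br
Why: Mono-addition of the alkenyl Grignard reagent to the γ-lactone should stop at the magnesium hemiketal alkoxide at low temperature (the first equivalent deprotonates O13) and release the isopropenyl ketone on work-up.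

Step 8
Reactants: 13 the hydroxy enone of step 7; 14 crotonaldehyde
Product: 15 (2E,5S)-5-hydroxy-5-[(2R,5S)-5-[(2R)-2-hydroxy-6-methyl-5-oxohept-6-en-2-yl]-2-methyloxolan-2-yl]pent-2-enal
Conditions: crotonaldehyde (5 equiv), Hoveyda–Grubbs second-generation catalyst RuCl2(H2IMes)(=CH-C6H4-2-OiPr) (5 mol %), CH2Cl2, 40 °C
Reagents that add atoms: crotonaldehyde (14), C/C=C/C=O
Why: Olefin cross-metathesis of the monosubstituted alkene with excess crotonaldehyde should give the (E)-enal, the electron-poor 1,1-disubstituted isopropenyl ketone and the free hydroxyls being spectators.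

Step 9
Reactants: 15 the enal of step 8; 16 dibenzyl malonate
Product: 18 dibenzyl 2-[(4S,6S)-2-hydroxy-6-[(2R,5S)-5-[(2R)-2-hydroxy-6-methyl-5-oxohept-6-en-2-yl]-2-methyloxolan-2-yl]oxan-4-yl]propanedioate (anomer mixture), via Michael adduct aldehyde 17 (not isolated)
Conditions: dibenzyl malonate (1.5 equiv), (R)-α,α-diphenylprolinol trimethylsilyl ether (10 mol %), EtOH, 0 → 23 °C
Reagents that add atoms: dibenzyl malonate (16), O=C(CC(=O)OCc1ccccc1)OCc1ccccc1
Why: In this iminium-catalysed Michael addition the (R)-diarylprolinol silyl ether shields one face of the (E)-iminium ion so that malonate adds to the other and sets C1 under catalyst control, and the aldehyde is then trapped by O13 as the six-membered lactol with both ring substituents equatorial.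

Step 10
Reactants: 18 the lactol of step 9; 19 N-hydroxyphthalimide
Product: 20 dibenzyl 2-[(4S,6S)-2-[(1,3-dioxoisoindolin-2-yl)oxy]-6-[(2R,5S)-5-[(2R)-2-hydroxy-6-methyl-5-oxohept-6-en-2-yl]-2-methyloxolan-2-yl]oxan-4-yl]propanedioate (anomer mixture)
Conditions: N-hydroxyphthalimide (1.5 equiv), PPh3, diisopropyl azodicarboxylate, THF, 0 → 23 °C
Reagents that add atoms: N-hydroxyphthalimide (19), O=C1c2ccccc2C(=O)N1O
Why: A Mitsunobu reaction should join the lactol hydroxyl to the acidic N–OH group to give the anomeric N-alkoxyphthalimide, the tertiary C8 alcohol being too hindered to react.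

Step 11
Reactants: 20 the N-alkoxyphthalimide of step 10
Product: 21 dibenzyl 2-[(4S,6S)-2-[(1,3-dioxoisoindolin-2-yl)oxy]-6-[(2R,5S)-2-methyl-5-[(2R,4Z)-6-methyl-2,5-bis(triethylsilyloxy)hepta-4,6-dien-2-yl]oxolan-2-yl]oxan-4-yl]propanedioate
Conditions: Et3SiOTf (3 equiv), Et3N (6 equiv), CH2Cl2, −78 → −20 °C; cold aq. NaHCO3
Reagents that add atoms: triethylsilyl trifluoromethanesulfonate, CC[Si](CC)(CC)OS(=O)(=O)C(F)(F)F
Why: Soft enolisation with silyl triflate and amine should turn the ketone into the cross-conjugated 2-silyloxydiene (only the C6 side carries α-hydrogens) and silylate the tertiary C8 alcohol, any silyl ketene acetal of the malonate being hydrolysed in the bicarbonate work-up.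

Step 12
Reactants: 21 the silyl dienol ether of step 11
Product: 23 benzyl ester lactone (1R,4R,8R,9S,12R,13S; the target skeleton with CH(CO2CH2Ph) at C15 in place of C=CH2; C15 epimers), via macrocyclic silyl enol ether formate 22 (not isolated)
Conditions: fac-Ir(ppy)3 (2 mol %), degassed MeCN (1 mM), 4 Å sieves, 450 nm LEDs, 23 °C; then 1 M aq. HCl/THF (1:1), 23 °C
Reagents that add atoms: none
Why: Proposed new method: excited fac-Ir(ppy)3 (trivalent iridium) transfers an electron to the N-alkoxyphthalimide, N–O cleavage gives the anomeric alkoxy radical, and β-scission of its ring C–C bond leaves O13 as a formate and gives the primary C2 radical, which adds to the free CH2 terminus (C3) of the 2-silyloxydiene; the 2-silyloxyallyl radical is oxidised by tetravalent iridium to the allyl cation, a benzyl ester carbonyl oxygen of the malonate adds to its tertiary terminus C4, and phthalimide anion removes the benzyl group, so the sequence is redox-neutral. The closest known reaction types are the reductive alkoxy-radical β-fragmentation of lactol-derived N-alkoxyphthalimides, radical macrocyclisation onto enones, and the radical–polar crossover 1,2-alkyl-acyloxylation of styrenes, 1,3-dienes and enol silanes with redox-active esters; their merger into a macrocyclising carbolactonisation, and the use of an enol silane to make an α-keto carbon cationic, are new. The carbocycle closes 14-endo-trig (both diene carbons C3 and C4 end up in the ring) and the oxepan-2-one closes 7-exo onto the allyl cation. C4 is the only new stereocentre and is set in the lactonisation under control of C1 and the macrocycle: in the chair-like seven-membered transition state the ring bonds C1–C14 and C4–C5, tied together by the ten-atom bridge that holds the cis-THF, should lie pseudo-equatorial and trans, which puts the C18 methyl pseudo-axial and gives (4R). The step needs cyclisation to outrun bimolecular radical decay (1 mM, no hydrogen-atom donor, the cis-THF as a turn, and the masked acrylate at C15 removing a 1,2-vinyl shift and intermolecular addition), oxidation to follow C–C bond formation (tetravalent iridium at about +0.8 V oxidises the electron-rich allyl radical but not the dienol silane, whereas the α-keto radical from the free enone could not be oxidised), and oxygen to add at C4 and not C6 (seven- against nine-membered ring, tertiary terminus) with no competing ether formation (O8 silylated, O13 formylated). The aqueous acid then hydrolyses the silyl enol ether to the C5 ketone and removes the C8 silyl ether and the C13 formate.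

Step 13
Reactants: 23 the benzyl ester lactone of step 12; 24 paraformaldehyde
Product: 26 CNP0266269.2, (1R,4R,8R,9S,12R,13S)-9,12-epoxy-8,13-dihydroxy-5-oxocembr-15(17)-en-16,4-olide, via carboxy lactone 25 (not isolated)
Conditions: H2 (1 atm), Pd/C, EtOAc, 23 °C; filter; then (CH2O)n, Et2NH, THF, 65 °C
Reagents that add atoms: paraformaldehyde (24), C=O
Why: Hydrogenolysis of the benzyl ester should give the malonic half-acid lactone, and a Mannich reaction with formaldehyde and diethylamine followed by decarboxylative elimination should install the exocyclic C15=C17 methylene and remove the temporary C15 stereocentre (decarboxylative methylenation).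

**Compound list**

1 | methacrolein | CC(=C)C=O | starting material
2 | allylmagnesium bromide | C=CC[Mg]Br | starting material
3 | rac-2-methylhexa-1,5-dien-3-ol | CC(=C)C(O)CC=C | intermediate
4 | triethyl orthoacetate | CCOC(C)(OCC)OCC | starting material
5 | ethyl (4E)-4-methylocta-4,7-dienoate | CCOC(=O)CC/C(C)=C/CC=C | intermediate
6 | isopropenylmagnesium bromide | CC(=C)[Mg]Br | starting material
7 | (4E)-4-methylocta-4,7-dienal (not isolated) | O=CCC/C(C)=C/CC=C | intermediate
8 | rac-(6E)-2,6-dimethyldeca-1,6,9-trien-3-ol | CC(=C)C(O)CC/C(C)=C/CC=C | intermediate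
9 | ethyl (4E,8E)-4,8-dimethyldodeca-4,8,11-trienoate | CCOC(=O)CC/C(C)=C/CC/C(C)=C/CC=C | intermediate
10 | ethyl (4S,5S,8S,9S)-4,5:8,9-diepoxy-4,8-dimethyldodec-11-enoate | C=CC[C@@H]1O[C@@]1(C)CC[C@@H]2O[C@@]2(C)CCC(=O)OCC | intermediate
11 | (4S,5S,8S,9S)-4,5:8,9-diepoxy-4,8-dimethyldodec-11-enoic acid (not isolated) | C=CC[C@@H]1O[C@@]1(C)CC[C@@H]2O[C@@]2(C)CCC(=O)O | intermediate
12 | (5R)-5-[(2S,5R)-5-[(1S)-1-hydroxybut-3-en-1-yl]-5-methyloxolan-2-yl]-5-methyloxolan-2-one | C=CC[C@H](O)[C@@]1(C)CC[C@H](O1)[C@@]2(C)CCC(=O)O2 | intermediate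
13 | (6R)-6-hydroxy-6-[(2S,5R)-5-[(1S)-1-hydroxybut-3-en-1-yl]-5-methyloxolan-2-yl]-2-methylhept-1-en-3-one | C=CC[C@H](O)[C@@]1(C)CC[C@H](O1)[C@](C)(O)CCC(=O)C(C)=C | intermediate
14 | crotonaldehyde | C/C=C/C=O | starting material
15 | (2E,5S)-5-hydroxy-5-[(2R,5S)-5-[(2R)-2-hydroxy-6-methyl-5-oxohept-6-en-2-yl]-2-methyloxolan-2-yl]pent-2-enal | O=C/C=C/C[C@H](O)[C@@]1(C)CC[C@H](O1)[C@](C)(O)CCC(=O)C(C)=C | intermediate
16 | dibenzyl malonate | O=C(CC(=O)OCc1ccccc1)OCc1ccccc1 | starting material
17 | open-chain Michael adduct aldehyde, (S) at the new centre C1 (not isolated) | O=CC[C@@H](C(C(=O)OCc1ccccc1)C(=O)OCc2ccccc2)C[C@H](O)[C@@]3(C)CC[C@H](O3)[C@](C)(O)CCC(=O)C(C)=C | intermediate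
18 | dibenzyl 2-[(4S,6S)-2-hydroxy-6-[(2R,5S)-5-[(2R)-2-hydroxy-6-methyl-5-oxohept-6-en-2-yl]-2-methyloxolan-2-yl]oxan-4-yl]propanedioate | O=C(OCc1ccccc1)C(C(=O)OCc2ccccc2)[C@@H]3CC(O)O[C@@H](C3)[C@@]4(C)CC[C@H](O4)[C@](C)(O)CCC(=O)C(C)=C | intermediate
19 | N-hydroxyphthalimide | O=C1c2ccccc2C(=O)N1O | starting material
20 | dibenzyl 2-[(4S,6S)-2-[(1,3-dioxoisoindolin-2-yl)oxy]-6-[(2R,5S)-5-[(2R)-2-hydroxy-6-methyl-5-oxohept-6-en-2-yl]-2-methyloxolan-2-yl]oxan-4-yl]propanedioate | O=C(OCc1ccccc1)C(C(=O)OCc2ccccc2)[C@@H]3CC(ON4C(=O)c5ccccc5C4=O)O[C@@H](C3)[C@@]6(C)CC[C@H](O6)[C@](C)(O)CCC(=O)C(C)=C | intermediate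
21 | dibenzyl 2-[(4S,6S)-2-[(1,3-dioxoisoindolin-2-yl)oxy]-6-[(2R,5S)-2-methyl-5-[(2R,4Z)-6-methyl-2,5-bis(triethylsilyloxy)hepta-4,6-dien-2-yl]oxolan-2-yl]oxan-4-yl]propanedioate | O=C(OCc1ccccc1)C(C(=O)OCc2ccccc2)[C@@H]3CC(ON4C(=O)c5ccccc5C4=O)O[C@@H](C3)[C@@]6(C)CC[C@H](O6)[C@](C)(O[Si](CC)(CC)CC)C/C=C(\O[Si](CC)(CC)CC)C(C)=C | intermediate
22 | macrocyclic silyl enol ether formate (not isolated): (1R,4R,8R,9S,12R,13S) carbocycle with the oxepan-2-one closed, CH(CO2CH2Ph) at C15, OCHO at C13, OSiEt3 at C8, (5Z)-C5(OSiEt3)=C6 | O=C(OCc3ccccc3)C1C(=O)O[C@]2(C)CC[C@@H]1C[C@H](OC=O)[C@@]4(C)CC[C@H](O4)[C@](C)(O[Si](CC)(CC)CC)C/C=C2\O[Si](CC)(CC)CC | intermediate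
23 | benzyl ester lactone: (1R,4R,8R,9S,12R,13S) target skeleton with CH(CO2CH2Ph) at C15 (C15 epimers) | O=C(OCc3ccccc3)C1C(=O)O[C@]2(C)CC[C@@H]1C[C@H](O)[C@@]4(C)CC[C@H](O4)[C@](C)(O)CCC2=O | intermediate
24 | paraformaldehyde (formaldehyde source) | C=O | starting material
25 | carboxy lactone (not isolated): as 23 with CO2H at C15 | OC(=O)C1C(=O)O[C@]2(C)CC[C@@H]1C[C@H](O)[C@@]3(C)CC[C@H](O3)[C@](C)(O)CCC2=O | intermediate
26 | CNP0266269.2, (1R,4R,8R,9S,12R,13S)-9,12-epoxy-8,13-dihydroxy-5-oxocembr-15(17)-en-16,4-olide | C=C1C(=O)O[C@]2(C)CC[C@@H]1C[C@H](O)[C@@]1(C)CC[C@H](O1)[C@](C)(O)CCC2=O | target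

**Step count and risks**

Total step count: 13. Longest linear sequence: 13 steps (1 to 26; the route is fully linear).

Steps most likely to fail:

1. Step 12 (proposed new method). The 14-membered ring closure may lose to bimolecular radical decay, the allyl cation may lose a proton or the benzyl group may not be removed so that the lactone does not persist, and the oxygen may add to the wrong face of C4. The fallback splits C–C and C–O formation into known reactions, sets out from 20 and comes back at 25. The N-alkoxyphthalimide is fragmented under reductive Giese conditions (fac-Ir(ppy)3, Hantzsch ester, MeCN, 1 mM, blue LEDs), so that the C2 radical closes the ring 14-endo on the enone and the α-keto radical is reduced, giving macrocyclic ketone F1. Thermodynamic enol silane formation (Me3SiOTf, Et3N) gives tetrasubstituted silyl enol ether F2. Rubottom oxidation (m-CPBA, then citric acid) gives tertiary α-hydroxy ketone F3, with the C4 epimers separated. Hydrogenolysis (H2, Pd/C) gives malonic acid F4. Carbodiimide lactonisation through the acyl ketene closes the oxepanone on O4 and gives formate ester F5; only the C4 hydroxyl is within reach while O13 stays formylated. Mild hydrolysis of the formate (KHCO3, aqueous MeOH) gives 25, which enters the second stage of step 13.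

2. Step 11. The silyl triflate may ionise the anomeric N–O acetal, silylation of the hindered tertiary alcohol may stall, and the dienol ether may hydrolyse during work-up. The fallback replaces the silyl groups by a temporary ring, sets out from 20 and comes back at 23. Acid-catalysed dehydration of the γ-hydroxy enone through its hemiketal (pyridinium p-toluenesulfonate, 4 Å sieves, benzene, 60 °C) gives cyclic alkoxydiene F6, a 5-isopropenyl-2,3-dihydrofuran that protects O8 and activates the enone in one ring. The photoredox cascade of step 12 applied to F6 should give bridged macrocyclic enol ether F7. The aqueous HCl stage opens the enol ether and the formate to give 23.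

3. Step 9. γ-Deprotonation of the iminium ion (dienamine formation) may expel the δ-oxygen, and catalyst control over C1 may be weak next to the existing stereocentres. The fallback replaces conjugate addition by allylic substitution, sets out from 13 and comes back at 18. Cross-metathesis of 13 with allyl methyl carbonate (same ruthenium catalyst) gives (E)-allylic carbonate F8. Iridium-catalysed branched-selective allylic alkylation with dibenzyl malonate ([Ir(cod)Cl]2, chiral phosphoramidite ligand, Cs2CO3, THF) sets C1 under ligand control and gives vinyl malonate F9. Aldehyde-selective Wacker oxidation of the vinyl group (PdCl2(PhCN)2, CuCl2, AgNO2, t-BuOH/MeNO2, O2) gives aldehyde 17, which closes to 18.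

**Further compounds**

F1 | step 12 | macrocyclic ketone with CH(CH3) at C4 (C4 epimers), C13 formate, dibenzyl malonate on C1 | O=C(OCc1ccccc1)C(C(=O)OCc2ccccc2)[C@@H]3CCC(C)C(=O)CC[C@@](C)(O)[C@@H]4CC[C@@](C)(O4)[C@@H](OC=O)C3
F2 | step 12 | tetrasubstituted C4=C5 trimethylsilyl enol ether of F1 with C8 trimethylsilyl ether | O=C(OCc1ccccc1)C(C(=O)OCc2ccccc2)[C@@H]3CCC(C)=C(O[Si](C)(C)C)CC[C@@](C)(O[Si](C)(C)C)[C@@H]4CC[C@@](C)(O4)[C@@H](OC=O)C3
F3 | step 12 | (4R) tertiary α-hydroxy ketone, C13 formate, dibenzyl malonate on C1 | O=C(OCc1ccccc1)C(C(=O)OCc2ccccc2)[C@@H]3CC[C@@](C)(O)C(=O)CC[C@@](C)(O)[C@@H]4CC[C@@](C)(O4)[C@@H](OC=O)C3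
F4 | step 12 | malonic acid from F3 | OC(=O)C(C(=O)O)[C@@H]1CC[C@@](C)(O)C(=O)CC[C@@](C)(O)[C@@H]2CC[C@@](C)(O2)[C@@H](OC=O)C1
F5 | step 12 | C13 formate of carboxy lactone 25 | OC(=O)C1C(=O)O[C@]2(C)CC[C@@H]1C[C@H](OC=O)[C@@]3(C)CC[C@H](O3)[C@](C)(O)CCC2=O
F6 | step 11 | cyclic alkoxydiene: 20 with the γ-hydroxy enone closed to a 5-isopropenyl-2,3-dihydrofuran | O=C(OCc1ccccc1)C(C(=O)OCc2ccccc2)[C@@H]3CC(ON4C(=O)c5ccccc5C4=O)O[C@@H](C3)[C@@]6(C)CC[C@H](O6)[C@@]7(C)CC=C(C(C)=C)O7
F7 | step 11 | bridged macrocyclic enol ether: lactone closed, O8 bonded to C5 of a C5=C6 enol ether, C13 formate, benzyl ester at C15 | O=C(OCc3ccccc3)C1C(=O)O[C@]2(C)CC[C@@H]1C[C@H](OC=O)[C@@]4(C)CC[C@H](O4)[C@@]5(C)CC=C2O5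
F8 | step 9 | (E)-allylic methyl carbonate from 13 | COC(=O)OC/C=C/C[C@H](O)[C@@]1(C)CC[C@H](O1)[C@](C)(O)CCC(=O)C(C)=C
F9 | step 9 | branched vinyl malonate, (S) at C1 | C=C[C@@H](C(C(=O)OCc1ccccc1)C(=O)OCc2ccccc2)C[C@H](O)[C@@]3(C)CC[C@H](O3)[C@](C)(O)CCC(=O)C(C)=C
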